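The target was what you asked a quick number for, and I took it from the flask as it stood.

substrate 10 mM; gas phase 2.0 mM (held); protic impurity 2.00 mM; time 1.5 min

1. target at 1.5 min, in percent of the substrate charged
2. the change that raises the amount of target at 1.5 min, in percent of the substrate charged most ("none" if none brings more than 2 percentage points) (Tuesday's / Saturday's / none)
3. amount of target at 1.5 min, in percent of the substrate charged, after Saturday's

- Tuesday's: doubling the transfer coefficient of step 1, all else as stated
- Saturday's: doubling the saturation concentration of gas phase, all else as stated

- at the start none of the gas is dissolved
- run time (flask): 1.5 min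

I counted turnovers before I looked at your forecast.

1. Gas had to pay first for 10 mM of substrate and 2.00 mM of protic impurity. Transfer into empty solution delivered at most 1.50 mM s⁻¹, so that took about 8.00 s, shorter than the 1.5 min run.

2. Over that time I let the substrate fall evenly, so it stood on average at half its charge. At 0.037 s⁻¹ the side reaction then took a fraction of about 0.148.

3. I then held [dissolved gas] near 2.0 mM, which makes the loss of target pseudo-first-order. Multiplying 1.1 L mol⁻¹ s⁻¹ by 2.0 mM and 1.5 min gave 0.198. I call that the over-reaction count, the turnovers one target molecule undergoes at saturation during the run.

4. What the side reaction spared, multiplied by the exponential of minus the count, gave 69.9 %.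

5. Tuesday's cut the filling time to half and left the count alone, which gave 76.0 %. Saturday's also cut the filling time to half but made the count twice as large, which gave 62.3 %. I chose Tuesday's.

The forecast said 73 %, Tuesday's and 65 %, on these grounds: “doubling saturation trims the side loss similarly but about doubles the dissolved gas level and over-reaction, so the yield falls”. My 69.9 % stood lower, but we chose the same change.

    gas phase ⇌ dissolved gas, rate k1*(csat - [dissolved gas]) (k1 = 0.75 s⁻¹, csat = 2.0 mM)
    substrate + dissolved gas → target (k2 = 800 L mol⁻¹ s⁻¹)
    substrate → side product (k3 = 0.037 s⁻¹)
    dissolved gas + protic impurity → quenched reagent (k4 = 250 L mol⁻¹ s⁻¹)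
    dissolved gas + target → over-reaction product (k5 = 1.1 L mol⁻¹ s⁻¹)
    dissolved gas → decomposed reagent (k6 = 0.045 s⁻¹)

The flask gave 72.6 %, and 64.9 % after Saturday's, so the forecast held. Tuesday's brought 3.4 percentage points and Saturday's −7.7 points. At 0.750 min [dissolved gas] stood at 93.3 % of saturation, with target at 79.7 %. Applying the remaining half of the count to that reading gave me 72.2 % for the end of the run.

In the neighbour flask with 1.2 mM of protic impurity, the count has no impurity term, so it stayed 0.198 and I expected unchanged over-reaction. That flask gave 13.3 % of over-reaction product and 72.8 % of target.

Its constants were set for the occasion, and the outcome is calculated.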